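**Retrosynthetic overview**
- Cinnamate: Heck arylation of the 6β-acrylate with iodobenzene; the acrylate comes from the 6β-hydroxy enal and acryloyl chloride.
- Enal: selective oxidation of the C15 primary alcohol of a 6β,15-diol, then base conjugation of the ring A alkene (C2=C3 to C3=C4); the diol comes from LiAlH4 reduction of a trans-decalone C15 pivalate, which sets C6.
- Ring B (key step): one-carbon ring expansion of a cis-hydrindenone (cyclopentanone to cyclohexanone) by Lewis-acid-catalysed insertion of 1-diazo-2-methylpropane with 1,2-shift of the C8 methylene; this brings in C7 with its isopropyl group, and C5/C7 are then equilibrated to the trans-fused isomer.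
- Ring A and the quaternary C10: catalytic enantioselective Diels–Alder reaction of 3-methylcyclopent-2-en-1-one with (E)-penta-2,4-dienyl pivalate.
- Ring order: five-membered precursor of ring B (bought), then ring A (cycloaddition), then ring B (ring expansion).

Assumption: (2E)-penta-2,4-dien-1-ol is bought as a catalogue compound; locants C1–C15 are eudesmane locants (C10 = methyl-bearing ring-fusion carbon, C5 = ring-fusion CH, C6 = oxygenated carbon, C7 = isopropyl-bearing carbon, C15 = carbon on C4) and β means the face of the C10 methyl group.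

**Step 1**
Reactants: 1 (2E)-penta-2,4-dien-1-ol
Product: 2 (2E)-penta-2,4-dien-1-yl 2,2-dimethylpropanoate
Conditions: PivCl (1.1 equiv), pyridine, 4-(dimethylamino)pyridine (DMAP, 5 mol %), CH2Cl2, 0 → 23 °C
Reagents that add atoms: pivaloyl chloride, CC(C)(C)C(=O)Cl
Why: Acylation of the primary alcohol (pivalate protection) masks C15-OH in a form that tolerates the Lewis acids of steps 2 and 4 and is removed without an extra step by the hydride of step 5; no stereocentre is formed.

**Step 2**
Reactants: 2 (2E)-penta-2,4-dien-1-yl 2,2-dimethylpropanoate; 3 3-methylcyclopent-2-en-1-one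
Product: 4 [(3aS,7R,7aR)-3a-methyl-1-oxo-2,3,3a,4,7,7a-hexahydro-1H-inden-7-yl]methyl 2,2-dimethylpropanoate (cis-fused; 3a-CH3, 7a-H and 7-H on the same face)
Conditions: (R)-3,3-diphenyl-1-(2-methylphenyl)tetrahydro-1H,3H-pyrrolo[1,2-c][1,3,2]oxazaborole (20 mol %), AlBr3 (16 mol %), 2 (3 equiv), CH2Cl2, −40 → −20 °C
Reagents that add atoms: none
Why: Proposed new method: an AlBr3-activated chiral oxazaborolidinium Lewis acid is used for an enantioselective Diels–Alder reaction of a β-methyl cyclopentenone, a dienophile class for which this catalysis has not been shown (closest known reaction type: oxazaborolidinium-catalysed Diels–Alder reactions of cyclic enones without a β-substituent); the cationic boron binds the carbonyl oxygen syn to the vinylic α-C–H, the aryl group shields one enone face, and the diene adds endo to the open face with its unsubstituted terminus (largest HOMO coefficient) bonding to the β-carbon (largest LUMO coefficient), which sets the quaternary C10 by catalyst control and the cis ring fusion and C4 centre by suprafacial endo addition, while ring strain of the cyclopentenone and the high Lewis acidity of the catalyst offset the rate-retarding β-methyl group.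

**Step 3**
Reactants: 5 2-methylpropanal
Product: 6 (E)-1-(tert-butyldimethylsilyl)-2-(2-methylpropylidene)hydrazine
Conditions: TBSNHNHTBS (1.05 equiv), Sc(OTf)3 (0.1 mol %), neat, 0 → 23 °C, then vacuum
Reagents that add atoms: 1,2-bis(tert-butyldimethylsilyl)hydrazine, CC(C)(C)[Si](C)(C)NN[Si](C)(C)C(C)(C)C
Why: Sc(OTf)3-catalysed condensation (hydrazone formation) of the aldehyde with the bis-silyl hydrazine gives an isolable N-silyl hydrazone that resists azine formation and serves as the precursor of diazoalkane 7; no stereocentre is formed.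

**Step 4**
Reactants: 4 [(3aS,7R,7aR)-3a-methyl-1-oxo-2,3,3a,4,7,7a-hexahydro-1H-inden-7-yl]methyl 2,2-dimethylpropanoate; 6 (E)-1-(tert-butyldimethylsilyl)-2-(2-methylpropylidene)hydrazine
Product: 9 [(1R,4aS,7S,8aS)-4a-methyl-8-oxo-7-(propan-2-yl)-1,4,4a,5,6,7,8,8a-octahydronaphthalen-1-yl]methyl 2,2-dimethylpropanoate (trans-fused), via 1-diazo-2-methylpropane 7 (not isolated), via cis-fused decalone C7-epimer mixture 8 (not isolated)
Conditions: 6 (2 equiv), PhIF2 (2 equiv), 2-chloropyridine, CH2Cl2, −78 → −30 °C, cold filtration through K2CO3; filtrate added to 4, Sc(OTf)3 (10 mol %), PhMe, −78 → −20 °C; then NaOMe (0.3 equiv), MeOH, 23 °C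
Reagents that add atoms: none
Why: Oxidation of the N-silyl hydrazone by PhIF2 gives the non-stabilised diazoalkane 7, whose carbon adds to the Sc(OTf)3-activated ketone, and in the diazonium alkoxide the less substituted C8 methylene undergoes the 1,2-shift to the former diazo carbon with loss of N2 (Tiffeneau–Demjanov-type diazoalkane ring expansion), turning the cyclopentanone into the cyclohexanone ring B with C7 carrying the isopropyl group; NaOMe then epimerises C5 and C7 (both α to the ketone) to the thermodynamically preferred trans-fused isomer in which isopropyl and CH2OPiv are equatorial.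

**Step 5**
Reactants: 9 [(1R,4aS,7S,8aS)-4a-methyl-8-oxo-7-(propan-2-yl)-1,4,4a,5,6,7,8,8a-octahydronaphthalen-1-yl]methyl 2,2-dimethylpropanoate
Product: 10 (1R,2S,4aS,8R,8aS)-8-(hydroxymethyl)-4a-methyl-2-(propan-2-yl)-1,2,3,4,4a,5,8,8a-octahydronaphthalen-1-ol (6β,15-diol)
Conditions: LiAlH4 (3 equiv), THF, −20 → 23 °C; H2O, aq. NaOH work-up
Reagents that add atoms: none
Why: Hydride reduction in which the axial (β) trajectory at C6 is blocked by the 1,3-diaxial C10 methyl group, so hydride enters equatorially and gives the axial 6β-alcohol (the outcome known for 6-oxo-5α-steroids), while LiAlH4 also cleaves the pivalate to free the C15 alcohol.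

**Step 6**
Reactants: 10 (1R,2S,4aS,8R,8aS)-8-(hydroxymethyl)-4a-methyl-2-(propan-2-yl)-1,2,3,4,4a,5,8,8a-octahydronaphthalen-1-ol
Product: 12 (4aR,7S,8R,8aR)-8-hydroxy-4a-methyl-7-(propan-2-yl)-3,4,4a,5,6,7,8,8a-octahydronaphthalene-1-carbaldehyde, via deconjugated hydroxy aldehyde 11 (not isolated)
Conditions: 2,2,6,6-tetramethylpiperidin-1-oxyl (TEMPO, 10 mol %), PhI(OAc)2 (1.1 equiv), CH2Cl2, 23 °C; aq. Na2S2O3 wash; 1,8-diazabicyclo[5.4.0]undec-7-ene (DBU, 0.3 equiv), CH2Cl2, 23 °C
Reagents that add atoms: none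
Why: Oxoammonium (TEMPO) oxidation is selective for the primary alcohol over the hindered axial secondary one and stops at aldehyde 11 because the 6β-axial oxygen and the 4α-formyl group cannot close a lactol; DBU then moves the C2=C3 bond into conjugation through the dienolate (γ-protonation), which removes the C4 stereocentre and leaves C5 untouched.

**Step 7**
Reactants: 12 (4aR,7S,8R,8aR)-8-hydroxy-4a-methyl-7-(propan-2-yl)-3,4,4a,5,6,7,8,8a-octahydronaphthalene-1-carbaldehyde; 13 prop-2-enoyl chloride
Product: 14 (1R,2S,4aR,8aR)-8-formyl-4a-methyl-2-(propan-2-yl)-1,2,3,4,4a,5,6,8a-octahydronaphthalen-1-yl prop-2-enoate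
Conditions: 13 (3 equiv), iPr2NEt (4 equiv), DMAP (20 mol %), CH2Cl2, 0 → 23 °C
Reagents that add atoms: none
Why: DMAP-catalysed acylation (nucleophilic catalysis via the acylpyridinium ion) esterifies the only hydroxyl group with retention at C6, and the enal is inert to these conditions.

**Step 8**
Reactants: 14 (1R,2S,4aR,8aR)-8-formyl-4a-methyl-2-(propan-2-yl)-1,2,3,4,4a,5,6,8a-octahydronaphthalen-1-yl prop-2-enoate; 15 iodobenzene
Product: 16 (1R,2S,4aR,8aR)-8-formyl-4a-methyl-2-(propan-2-yl)-1,2,3,4,4a,5,6,8a-octahydronaphthalen-1-yl (2E)-3-phenylprop-2-enoate (CNP0276672.1; eudesmane locants 5R,6R,7S,10R)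
Conditions: 15 (1.5 equiv), Pd(OAc)2 (5 mol %), Bu4NCl (1 equiv), NaHCO3 (2.5 equiv), DMF, 60 °C
Reagents that add atoms: none
Why: Mizoroki–Heck reaction under ligand-free phase-transfer conditions, in which oxidative addition of iodobenzene to zerovalent palladium formed in situ, syn insertion of the terminal acrylate alkene and syn β-hydride elimination give the (E)-cinnamate, while the trisubstituted enal alkene does not insert.

**Compound list**
1 | (2E)-penta-2,4-dien-1-ol | OC/C=C/C=C | starting material
2 | (2E)-penta-2,4-dien-1-yl 2,2-dimethylpropanoate | CC(C)(C)C(=O)OC/C=C/C=C | intermediate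
3 | 3-methylcyclopent-2-en-1-one | CC1=CC(=O)CC1 | starting material
4 | [(3aS,7R,7aR)-3a-methyl-1-oxo-2,3,3a,4,7,7a-hexahydro-1H-inden-7-yl]methyl 2,2-dimethylpropanoate | C1C[C@@]2(C)CC=C[C@@H](COC(=O)C(C)(C)C)[C@H]2C1=O | intermediate
5 | 2-methylpropanal | CC(C)C=O | starting material
6 | (E)-1-(tert-butyldimethylsilyl)-2-(2-methylpropylidene)hydrazine | CC(C)/C=N/N[Si](C)(C)C(C)(C)C | intermediate
7 | 1-diazo-2-methylpropane | CC(C)C=[N+]=[N-] | intermediate
8 | [(1R,4aS,8aR)-4a-methyl-8-oxo-7-(propan-2-yl)-1,4,4a,5,6,7,8,8a-octahydronaphthalen-1-yl]methyl 2,2-dimethylpropanoate (cis-fused; mixture of C7 epimers, C7 left undefined) | CC(C)C1CC[C@@]2(C)CC=C[C@@H](COC(=O)C(C)(C)C)[C@H]2C1=O | intermediate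
9 | [(1R,4aS,7S,8aS)-4a-methyl-8-oxo-7-(propan-2-yl)-1,4,4a,5,6,7,8,8a-octahydronaphthalen-1-yl]methyl 2,2-dimethylpropanoate | CC(C)[C@@H]1CC[C@@]2(C)CC=C[C@@H](COC(=O)C(C)(C)C)[C@@H]2C1=O | intermediate
10 | (1R,2S,4aS,8R,8aS)-8-(hydroxymethyl)-4a-methyl-2-(propan-2-yl)-1,2,3,4,4a,5,8,8a-octahydronaphthalen-1-ol | CC(C)[C@@H]1CC[C@@]2(C)CC=C[C@@H](CO)[C@@H]2[C@@H]1O | intermediate
11 | (1R,4aS,7S,8R,8aS)-8-hydroxy-4a-methyl-7-(propan-2-yl)-1,4,4a,5,6,7,8,8a-octahydronaphthalene-1-carbaldehyde | CC(C)[C@@H]1CC[C@@]2(C)CC=C[C@@H](C=O)[C@@H]2[C@@H]1O | intermediate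
12 | (4aR,7S,8R,8aR)-8-hydroxy-4a-methyl-7-(propan-2-yl)-3,4,4a,5,6,7,8,8a-octahydronaphthalene-1-carbaldehyde | CC(C)[C@@H]1CC[C@@]2(C)CCC=C(C=O)[C@@H]2[C@@H]1O | intermediate
13 | prop-2-enoyl chloride | C=CC(=O)Cl | starting material
14 | (1R,2S,4aR,8aR)-8-formyl-4a-methyl-2-(propan-2-yl)-1,2,3,4,4a,5,6,8a-octahydronaphthalen-1-yl prop-2-enoate | CC(C)[C@@H]1CC[C@@]2(C)CCC=C(C=O)[C@@H]2[C@@H]1OC(=O)C=C | intermediate
15 | iodobenzene | Ic1ccccc1 | starting material
16 | (1R,2S,4aR,8aR)-8-formyl-4a-methyl-2-(propan-2-yl)-1,2,3,4,4a,5,6,8a-octahydronaphthalen-1-yl (2E)-3-phenylprop-2-enoate | CC(C)[C@@H]1CC[C@@]2(C)CCC=C(C=O)[C@@H]2[C@@H]1OC(=O)/C=C/c1ccccc1 | target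

**Step count**
Total: 8 steps. Longest linear sequence: 7 steps (steps 1, 2, 4, 5, 6, 7, 8); step 3 is a one-step side branch.

**Three steps most likely to fail**

Risk at step 2 (the proposed new step). The β-methyl group may make the enone too unreactive, the dienyl ester may ionise under the strong Lewis acid, or the enantioselectivity may be low or of the opposite sense (in the last case the (S)-catalyst is used). The fallback uses known chemistry and sets out from 2 and 3. An AlCl3-promoted Diels–Alder reaction (0.5 equiv, PhMe, 40 °C; known for β-methyl cycloalkenones with 1-substituted dienes) gives the racemic endo adduct, that is 4 together with the enantiomeric hydrindenone F1. The racemate is ketalised with (1R,2R)-1,2-diphenylethane-1,2-diol (TsOH, PhH, reflux, water removal) to the diphenyldioxolane ketal F2 (from 4) and the diastereomeric ketal F3 (from F1). These are separated by chromatography or crystallisation, and hydrolysis of F2 (aq. HCl, THF, 23 °C) comes back to the route at 4.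

Risk at step 4. Fluoride by-products of the diazoalkane generation may deactivate Sc(OTf)3, the α-branched diazoalkane may give epoxide instead of insertion, or the ring-fusion methine may migrate in part. The fallback sets out from 4 and replaces the unstable diazoalkane by ethyl diazoacetate. BF3·OEt2-promoted ring expansion (CH2Cl2, 0 °C; methylene migration) gives the ring-expanded β-keto ester F4. C-Alkylation with 2-iodopropane (K2CO3, DMF, 50 °C) gives the isopropylated β-keto ester F5. Krapcho dealkoxycarbonylation (LiCl, wet DMSO, 150 °C) followed by NaOMe/MeOH equilibration comes back to the route at 9.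

Risk at step 5. The two equatorial groups flanking the ketone may slow equatorial hydride entry and erode the 6β selectivity. The fallback sets out from 9 and changes from intermolecular to hydroxyl-directed hydride delivery. Methanolysis of the pivalate (NaOMe, MeOH, 50 °C) gives the hydroxy ketone F6. Its C15 hydroxyl lies next to the equatorial site of C6, so Me4NBH(OAc)3 (AcOH/MeCN, −20 °C; directed reduction of the Evans–Saksena type) delivers hydride equatorially and comes back to the route at 10.

**Further compounds**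
F1 | step 2 | [(3aR,7S,7aS)-3a-methyl-1-oxo-2,3,3a,4,7,7a-hexahydro-1H-inden-7-yl]methyl 2,2-dimethylpropanoate (enantiomer of 4) | C1C[C@]2(C)CC=C[C@H](COC(=O)C(C)(C)C)[C@@H]2C1=O
F2 | step 2 | [(4R,5R,3a'S,7'R,7a'R)-3a'-methyl-4,5-diphenyl-2',3',3a',4',7',7a'-hexahydrospiro[[1,3]dioxolane-2,1'-inden]-7'-yl]methyl 2,2-dimethylpropanoate (ketal of 4) | C1C[C@@]2(C)CC=C[C@@H](COC(=O)C(C)(C)C)[C@H]2C13O[C@H](c4ccccc4)[C@@H](c4ccccc4)O3
F3 | step 2 | [(4R,5R,3a'R,7'S,7a'S)-3a'-methyl-4,5-diphenyl-2',3',3a',4',7',7a'-hexahydrospiro[[1,3]dioxolane-2,1'-inden]-7'-yl]methyl 2,2-dimethylpropanoate (ketal of F1) | C1C[C@]2(C)CC=C[C@H](COC(=O)C(C)(C)C)[C@@H]2C13O[C@H](c4ccccc4)[C@@H](c4ccccc4)O3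
F4 | step 4 | ethyl (4aS,8R,8aR)-4a-methyl-1-oxo-8-[(2,2-dimethylpropanoyloxy)methyl]-1,2,3,4,4a,5,8,8a-octahydronaphthalene-2-carboxylate (cis-fused; C2 epimers and enol, C2 left undefined) | CCOC(=O)C1CC[C@@]2(C)CC=C[C@@H](COC(=O)C(C)(C)C)[C@H]2C1=O
F5 | step 4 | ethyl (4aS,8R,8aR)-4a-methyl-1-oxo-8-[(2,2-dimethylpropanoyloxy)methyl]-2-(propan-2-yl)-1,2,3,4,4a,5,8,8a-octahydronaphthalene-2-carboxylate (cis-fused; C2 epimer mixture, C2 left undefined) | CCOC(=O)C1(C(C)C)CC[C@@]2(C)CC=C[C@@H](COC(=O)C(C)(C)C)[C@H]2C1=O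
F6 | step 5 | (2S,4aS,8R,8aS)-8-(hydroxymethyl)-4a-methyl-2-(propan-2-yl)-3,4,4a,5,8,8a-hexahydronaphthalen-1(2H)-one | CC(C)[C@@H]1CC[C@@]2(C)CC=C[C@@H](CO)[C@@H]2C1=O
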